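Ring A (O1 on C8a, OH on C5 and C7, alkyl branch at C4a) and the aryl ring on C2 share the 1,3,5-trioxygenated, mono-alkylated pattern of a triketide chain closed through carbon. Closed through oxygen, the same chain is a 6-methyl-2-pyranone whose 4-oxygen becomes O1. The route therefore cuts C5–C6 and C2'–C3' and carries both arenes as pyranones. One methoxide treatment opens both lactones and recloses each chain by Claisen condensation, making both benzene rings while C2, C3 and C4 stay as set. The substrate is a 3,4-dihydropyrano[4,3-b]pyran-5-one with isobutyl on C4, isopropyl on C3 and a 4-methoxy-6-methyl-2-oxopyran-3-yl group on C2. Fourfold formylation and one demethylation finish.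

Key step: step 6

Remark: all bicyclic intermediates carry the chroman numbering of the target (O1, C2, C3, C4, C4a, C5–C8, C8a; primes for the ring on C2), and it is assumed that vibrational circular dichroism settles which enantiomer of 7 is (S) before material is carried on.

Step 1
Reactants: 1 1,1-diethoxy-3-methylbutane (isovaleraldehyde diethyl acetal)
Product: 2 1-ethoxy-3-methylbut-1-ene (E/Z mixture)
Conditions: TsOH·H2O (0.5 mol%), quinoline (0.5 mol%), neat, 180 °C, EtOH then 2 distilled off
Reagents that add atoms: none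
Why: Acid-catalysed thermal loss of one alcohol from an acetal (acetal cracking) is the standard entry to simple alkyl enol ethers, and the E/Z ratio does not matter because the two carbons concerned (later C2 and C3) lose their configuration in step 2.

Step 2
Reactants: 3 triacetic acid lactone (4-hydroxy-6-methyl-2H-pyran-2-one); 4 isovaleraldehyde (3-methylbutanal); 2 1-ethoxy-3-methylbut-1-ene
Product: 7 rac-4-isobutyl-3-isopropyl-7-methyl-4H,5H-pyrano[4,3-b]pyran-5-one, via alkylidene dione 5 (not isolated), via ethyl acetal 6 (not isolated)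
Conditions: ethylenediammonium diacetate (10 mol%), 2 (4 equiv), 4 Å MS, toluene, 50 °C; then TsOH·H2O (10 mol%), reflux, EtOH removed
Reagents that add atoms: none
Why: The domino Knoevenagel/inverse-electron-demand hetero-Diels–Alder reaction is established for 4-hydroxy-2-pyranones, aliphatic aldehydes and enol ethers; excess 2 should intercept 5 before a second lactone adds, the ketone oxygen of 5 becomes O1, and acid-catalysed loss of ethanol makes all isomers of 6 converge on one racemic enol ether whose only stereocentre is C4.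

Step 3
Reactants: 7 rac-4-isobutyl-3-isopropyl-7-methyl-4H,5H-pyrano[4,3-b]pyran-5-one
Product: 8 (4S)-4-isobutyl-3-isopropyl-7-methyl-4H,5H-pyrano[4,3-b]pyran-5-one
Conditions: preparative SFC, amylose tris(3,5-dimethylphenylcarbamate) phase, CO2/iPrOH
Reagents that add atoms: none
Why: Chromatographic enantiomer separation on a polysaccharide chiral stationary phase is reliable for a neutral, UV-active lactone with a single stereocentre, and it fixes C4 as S, the only centre of the target that needs external control.

Step 4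
Reactants: 8 (4S)-4-isobutyl-3-isopropyl-7-methyl-4H,5H-pyrano[4,3-b]pyran-5-one; 3 triacetic acid lactone
Product: 10 (2R,3R,4S)-2-(4-hydroxy-6-methyl-2-oxo-2H-pyran-3-yl)-4-isobutyl-3-isopropyl-7-methyl-3,4-dihydro-2H,5H-pyrano[4,3-b]pyran-5-one, via oxocarbenium ion 9 (not isolated)
Conditions: 3 (1.1 equiv), Tf2NH (5 mol%), MeCN, 0 °C → rt
Reagents that add atoms: none
Why: This is a Brønsted-acid Friedel–Crafts-type C3-alkylation of a 4-hydroxy-2-pyranone by an oxocarbenium ion (any O-alkylated acetal reverts), and because strain against C5=O and the C3 isopropyl group holds the isobutyl group pseudoaxial, both the proton (at C3) and the nucleophile (at C2) should enter from the opposite face, which sets 3,4-cis and 2,3-trans.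

Step 5
Reactants: 10 (2R,3R,4S)-2-(4-hydroxy-6-methyl-2-oxo-2H-pyran-3-yl)-4-isobutyl-3-isopropyl-7-methyl-3,4-dihydro-2H,5H-pyrano[4,3-b]pyran-5-one
Product: 11 (2R,3R,4S)-4-isobutyl-3-isopropyl-2-(4-methoxy-6-methyl-2-oxo-2H-pyran-3-yl)-7-methyl-3,4-dihydro-2H,5H-pyrano[4,3-b]pyran-5-one
Conditions: Me2SO4 (1.5 equiv), K2CO3, acetone, rt
Reagents that add atoms: dimethyl sulfate, COS(=O)(=O)OC
Why: Williamson-type O-alkylation of 4-hydroxy-2-pyranones with dimethyl sulfate and K2CO3 gives the 4-methoxy-2-pyranone rather than the 2-methoxy-4-pyranone; the cap is needed because the free enolate would resist methoxide in step 6, and the weak base at room temperature leaves the three stereocentres alone.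

Step 6
Reactants: 11 (2R,3R,4S)-4-isobutyl-3-isopropyl-2-(4-methoxy-6-methyl-2-oxo-2H-pyran-3-yl)-7-methyl-3,4-dihydro-2H,5H-pyrano[4,3-b]pyran-5-one
Product: 13 (2R,3R,4S)-2-(2,4-dihydroxy-6-methoxyphenyl)-4-isobutyl-3-isopropylchroman-5,7-diol, via bis(keto ester) 12 (not isolated)
Conditions: NaOMe (15 equiv, 3 M in dry degassed MeOH), 0 °C → rt, then sealed tube, 120 °C; cooled, 1 M HCl to pH 2, THF, rt
Reagents that add atoms: none
Why: Methoxide adds to C5=O and to C2'=O, each lactone opens to a methyl ester plus the enolate of a methyl ketone (12), proton exchange supplies the terminal CH2 enolate, and its attack on the ester, loss of methoxide and enolisation give the resorcinolate, so that C5–C6 and C2'–C3' are made and 13 is simply an isomer of 11. The closest known reaction is the alkoxide-induced ring transformation (intramolecular Claisen, Dieckmann-like) of 4-methoxy-6-methyl-2-pyranone into phloroglucinol monomethyl ether, used here twice in one molecule. Ring A and the pendant ring both close in the 6-(enolendo)-exo-trig mode, favoured because ester and acetonyl arm stand cis on the former pyranone C3=C4 bond, and aromatisation makes each closure irreversible. No stereocentre is formed; C3 and C4 bear no acidic hydrogen, and C2, if it opens through a quinone methide, recloses in base or in the acidic work-up to the 2,3-trans diequatorial arrangement of the target. The step needs the C2–O1 bond to survive: the opened pendant chain is a dienolate with O1 in the β-position, so ring A has to open first, which changes O1 from a vinylogous carboxylate leaving group into the oxygen of an anionic chain and later of a phenolate. The substrate favours this order because C5=O has a free face opposite the pseudoaxial isobutyl group whereas C2'=O is screened on both faces by O1 and C3, which is why excess NaOMe acts in the cold before heating, and the O6' cap is methyl so that alkoxide exchange with the base is degenerate.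

Step 7
Reactants: 13 (2R,3R,4S)-2-(2,4-dihydroxy-6-methoxyphenyl)-4-isobutyl-3-isopropylchroman-5,7-diol
Product: 15 sideroxylonal A 6'-O-methyl ether, via tetrakis(iminium) salt 14 (not isolated)
Conditions: (chloromethylene)dimethyliminium chloride (10 equiv), DMF/MeCN, 0 °C → rt; then H2O, rt → 50 °C
Reagents that add atoms: (chloromethylene)dimethyliminium chloride, C[N+](C)=CCl.[Cl-]; water, O
Why: Vilsmeier–Haack formylation is known to place two formyl groups on free phloroglucinol rings, the four open positions C6, C8, C3' and C5' are each ortho or para to three oxygen donors, and the preformed reagent keeps the medium mild enough to limit ionisation at C2 until the rings have become electron-poor.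

Step 8
Reactants: 15 sideroxylonal A 6'-O-methyl ether
Product: 16 sideroxylonal A
Conditions: BCl3 (6 equiv, 1 M in CH2Cl2), CH2Cl2, −78 → 0 °C; then H2O
Reagents that add atoms: none
Why: Chelation-assisted Lewis-acid demethylation with BCl3 cleaves aryl methyl ethers that have an ortho carbonyl group, here O6'–CH3 next to the C5' formyl group, while the diformylated, electron-poor rings should keep C2–O1 and the three stereocentres intact.

Compound list
1 | 1,1-diethoxy-3-methylbutane | CCOC(CC(C)C)OCC | starting material
2 | 1-ethoxy-3-methylbut-1-ene (E/Z mixture) | CCOC=CC(C)C | intermediate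
3 | triacetic acid lactone (4-hydroxy-6-methyl-2H-pyran-2-one) | CC1=CC(O)=CC(=O)O1 | starting material
4 | isovaleraldehyde (3-methylbutanal) | CC(C)CC=O | starting material
5 | 6-methyl-3-(3-methylbutylidene)-2H-pyran-2,4(3H)-dione | CC(C)CC=C1C(=O)C=C(C)OC1=O | intermediate
6 | 2-ethoxy-4-isobutyl-3-isopropyl-7-methyl-3,4-dihydro-2H,5H-pyrano[4,3-b]pyran-5-one (racemic, diastereomer mixture) | CCOC1OC2=C(C(CC(C)C)C1C(C)C)C(=O)OC(C)=C2 | intermediate
7 | rac-4-isobutyl-3-isopropyl-7-methyl-4H,5H-pyrano[4,3-b]pyran-5-one | CC(C)CC1C(C(C)C)=COC2=C1C(=O)OC(C)=C2 | intermediate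
8 | (4S)-4-isobutyl-3-isopropyl-7-methyl-4H,5H-pyrano[4,3-b]pyran-5-one | CC(C)C[C@@H]1C2=C(C=C(C)OC2=O)OC=C1C(C)C | intermediate
9 | (3R,4S)-oxocarbenium ion (C2=O1+) derived from 8, triflimide ion pair | CC(C)C[C@@H]1C2=C(C=C(C)OC2=O)[O+]=C[C@@H]1C(C)C.FC(F)(F)S(=O)(=O)[N-]S(=O)(=O)C(F)(F)F | intermediate
10 | (2R,3R,4S)-2-(4-hydroxy-6-methyl-2-oxo-2H-pyran-3-yl)-4-isobutyl-3-isopropyl-7-methyl-3,4-dihydro-2H,5H-pyrano[4,3-b]pyran-5-one | CC(C)C[C@@H]1C2=C(C=C(C)OC2=O)O[C@@H](C2=C(O)C=C(C)OC2=O)[C@@H]1C(C)C | intermediate
11 | (2R,3R,4S)-4-isobutyl-3-isopropyl-2-(4-methoxy-6-methyl-2-oxo-2H-pyran-3-yl)-7-methyl-3,4-dihydro-2H,5H-pyrano[4,3-b]pyran-5-one | CC(C)C[C@@H]1C2=C(C=C(C)OC2=O)O[C@@H](C2=C(OC)C=C(C)OC2=O)[C@@H]1C(C)C | intermediate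
12 | methyl (2R,3R,4S)-4-isobutyl-3-isopropyl-2-[(1E)-2-methoxy-1-(methoxycarbonyl)-4-oxopent-1-en-1-yl]-6-(2-oxopropyl)-3,4-dihydro-2H-pyran-5-carboxylate (drawn neutral, present as bis-enolate) | CC(C)C[C@@H]1C(C(=O)OC)=C(CC(C)=O)O[C@@H](/C(C(=O)OC)=C(\OC)CC(C)=O)[C@@H]1C(C)C | intermediate
13 | (2R,3R,4S)-2-(2,4-dihydroxy-6-methoxyphenyl)-4-isobutyl-3-isopropylchroman-5,7-diol | CC(C)C[C@@H]1c2c(O)cc(O)cc2O[C@@H](c2c(O)cc(O)cc2OC)[C@@H]1C(C)C | intermediate
14 | 6,8,3',5'-tetrakis(dimethyliminiomethyl) derivative of 13, tetrachloride | CC(C)C[C@@H]1c2c(O)c(C=[N+](C)C)c(O)c(C=[N+](C)C)c2O[C@@H](c2c(O)c(C=[N+](C)C)c(O)c(C=[N+](C)C)c2OC)[C@@H]1C(C)C.[Cl-].[Cl-].[Cl-].[Cl-] | intermediate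
15 | sideroxylonal A 6'-O-methyl ether, (2R,3R,4S) | CC(C)C[C@@H]1c2c(O)c(C=O)c(O)c(C=O)c2O[C@@H](c2c(O)c(C=O)c(O)c(C=O)c2OC)[C@@H]1C(C)C | intermediate
16 | sideroxylonal A, (2R,3R,4S) | CC(C)C[C@@H]1c2c(O)c(C=O)c(O)c(C=O)c2O[C@@H](c2c(O)c(C=O)c(O)c(C=O)c2O)[C@@H]1C(C)C | target

Total step count: 8. Longest linear sequence: 8 steps (1 → 16).

Steps most likely to fail

Step 6. The C2–O1 bond may be cleaved before ring A has aromatised, either by β-elimination from the opened pendant chain or by quinone methide formation. The reaction may also stall after only one of the two ring transformations.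
- The fallback sets out from 8 and comes back at 16. The ring transformation is run once and earlier, on 8, where O1 sits on the sp2 carbon C2 and cannot leave.
- NaOMe in hot MeOH should give (4S)-4-isobutyl-3-isopropyl-4H-chromene-5,7-diol F1.
- Acid-catalysed Friedel–Crafts coupling of F1 with an excess of commercial phloroglucinol follows the same facial bias as step 4. It gives (2R,3R,4S)-2-(2,4,6-trihydroxyphenyl)-4-isobutyl-3-isopropylchroman-5,7-diol F2.
- Fourfold Vilsmeier–Haack formylation through the tetrakis(iminium) salt F3, then hydrolysis, leads to 16 directly with no methyl ether to remove.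

Step 4. Protonation at C3 may occur from both faces, the C3 proton may be lost reversibly during a slow coupling, or the cation may be captured through oxygen instead of carbon.
- The fallback sets out from 8 and comes back at 10, and it separates the two events.
- Camphorsulfonic acid in MeOH adds methanol to 8 to give (3R,4S)-4-isobutyl-3-isopropyl-2-methoxy-7-methyl-3,4-dihydro-2H,5H-pyrano[4,3-b]pyran-5-one F4. This is a stable acetal whose 3,4-cis isomer can be purified.
- Compound 3 is silylated with hexamethyldisilazane to 6-methyl-4-(trimethylsilyloxy)-2H-pyran-2-one F5.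
- A TMSOTf-promoted Mukaiyama-type coupling of the two at −78 °C, where the cation cannot equilibrate with the enol ether, forms the C2–C3' bond and gives 10.

Step 7. Acid may open the ring at C2 while the rings are still electron-rich, and the reaction may stall before the fourth formyl group is in place.
- The fallback sets out from 13 and comes back at 16. The four phenols are capped first (Me2SO4, K2CO3) to give (2R,3R,4S)-4-isobutyl-3-isopropyl-5,7-dimethoxy-2-(2,4,6-trimethoxyphenyl)chroman F6, which cannot form a quinone methide.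
- Rieche formylation (Cl2CHOMe, TiCl4), a reaction type used for twofold formylation of dimethoxyarenes, gives the 6,8,3',5'-tetracarbaldehyde F7.
- Every methoxy group in F7 has an ortho formyl neighbour, so excess BCl3 removes all five and delivers 16.

Further compounds
F1 | step 6 | (4S)-4-isobutyl-3-isopropyl-4H-chromene-5,7-diol | CC(C)C[C@@H]1c2c(O)cc(O)cc2OC=C1C(C)C
F2 | step 6 | (2R,3R,4S)-2-(2,4,6-trihydroxyphenyl)-4-isobutyl-3-isopropylchroman-5,7-diol | CC(C)C[C@@H]1c2c(O)cc(O)cc2O[C@@H](c2c(O)cc(O)cc2O)[C@@H]1C(C)C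
F3 | step 6 | 6,8,3',5'-tetrakis(dimethyliminiomethyl) derivative of F2, tetrachloride | CC(C)C[C@@H]1c2c(O)c(C=[N+](C)C)c(O)c(C=[N+](C)C)c2O[C@@H](c2c(O)c(C=[N+](C)C)c(O)c(C=[N+](C)C)c2O)[C@@H]1C(C)C.[Cl-].[Cl-].[Cl-].[Cl-]
F4 | step 4 | (3R,4S)-4-isobutyl-3-isopropyl-2-methoxy-7-methyl-3,4-dihydro-2H,5H-pyrano[4,3-b]pyran-5-one (anomer mixture) | CC(C)C[C@@H]1C2=C(C=C(C)OC2=O)OC(OC)[C@@H]1C(C)C
F5 | step 4 | 6-methyl-4-(trimethylsilyloxy)-2H-pyran-2-one | CC1=CC(O[Si](C)(C)C)=CC(=O)O1
F6 | step 7 | (2R,3R,4S)-4-isobutyl-3-isopropyl-5,7-dimethoxy-2-(2,4,6-trimethoxyphenyl)chroman | CC(C)C[C@@H]1c2c(OC)cc(OC)cc2O[C@@H](c2c(OC)cc(OC)cc2OC)[C@@H]1C(C)C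
F7 | step 7 | (2R,3R,4S)-2-(3,5-diformyl-2,4,6-trimethoxyphenyl)-4-isobutyl-3-isopropyl-5,7-dimethoxychroman-6,8-dicarbaldehyde | CC(C)C[C@@H]1c2c(OC)c(C=O)c(OC)c(C=O)c2O[C@@H](c2c(OC)c(C=O)c(OC)c(C=O)c2OC)[C@@H]1C(C)C
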